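**Retrosynthetic overview**
- Sanggenone H ⇐ tri-MOM flavanone ⇐ C2–O1 closure by intramolecular Mitsunobu etherification (inversion) of an (R)-β-hydroxy 2-hydroxyaryl ketone; the chromanone ring is formed last.
- That ketone ⇐ C4–C4a bond from 2-lithio-1,3,5-tris(MOMO)benzene and an (R)-β-silyloxy aldehyde, then oxidation and unmasking.
- Aldehyde ⇐ glycol cleavage of an L-malic-acid-derived dioxolane. Its (S)-centre first directs a chelation-controlled syn reduction of the aryl ketone (this sets C2) and is then excised; its carbon becomes C4.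
- Aryl ketone ⇐ 8-lithiochromene + (S)-dioxolanyl Weinreb amide (C2–C1′ bond).
- Chromene ⇐ aryl 1,1-dimethylpropargyl ether by Claisen / [1,5]-H / oxa-6π cascade from 4-bromoresorcinol; this key step forms the first ring.

Assumption: methyl (S)-2-(2,2-dimethyl-1,3-dioxolan-4-yl)acetate (catalogue compound made from L-malic acid) is the chiral starting material; the target is the (2S)-flavanone.

**Step 1**
Reactants: 1, 4-bromoresorcinol
Product: 2, 2-bromo-5-(methoxymethoxy)phenol
Conditions: NaH (2.1 equiv), DMF, 0 °C; MOMCl (1.0 equiv), –20 → 0 °C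
Reagents that add atoms: chloromethyl methyl ether, COCCl
Why: Williamson O-alkylation of the dianion goes to the more basic, unhindered phenoxide para to Br (the ortho-bromo phenoxide is less nucleophilic and shielded); the minor regioisomer and bis-ether are removed by chromatography.

**Step 2**
Reactants: 2, 2-bromo-5-(methoxymethoxy)phenol
Product: 3, 1-bromo-4-(methoxymethoxy)-2-[(2-methylbut-3-yn-2-yl)oxy]benzene
Conditions: 3-chloro-3-methylbut-1-yne, DBU, CuCl2·2H2O (cat.), MeCN, 0 °C → rt
Reagents that add atoms: 3-chloro-3-methylbut-1-yne, CC(C)(Cl)C#C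
Why: Cu-catalysed propargylic etherification puts the tertiary 1,1-dimethylpropargyl group on the hindered phenol without touching ArBr or the MOM ether.

**Step 3** (key step)
Reactants: 3, the aryl propargyl ether
Product: 4, 8-bromo-5-(methoxymethoxy)-2,2-dimethyl-2H-chromene
Conditions: PhNEt2, 190 °C
Reagents that add atoms: none
Why: Aryl propargyl ether Claisen cascade — [3,3]-sigmatropic shift to the only free ortho carbon (the C–Br side cannot rearomatise and reverts), enolisation, [1,5]-H shift and oxa-6π electrocyclisation — closes the 2,2-dimethyl-2H-chromene.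

**Step 4**
Reactants: 5, methyl (S)-2-(2,2-dimethyl-1,3-dioxolan-4-yl)acetate
Product: 6, (S)-2-(2,2-dimethyl-1,3-dioxolan-4-yl)-N-methoxy-N-methylacetamide
Conditions: MeNH(OMe)·HCl, i-PrMgCl, THF, –20 °C
Reagents that add atoms: N,O-dimethylhydroxylamine hydrochloride, CNOC.Cl
Why: Ester aminolysis by the chloromagnesium amide gives the Weinreb amide without touching the acetonide or the stereocentre.

**Step 5**
Reactants: 4, the bromochromene; 6, the Weinreb amide
Product: 7, 2-[(4S)-2,2-dimethyl-1,3-dioxolan-4-yl]-1-[5-(methoxymethoxy)-2,2-dimethyl-2H-chromen-8-yl]ethan-1-one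
Conditions: 4, t-BuLi (2 equiv), THF, –78 °C; then 6, –78 → 0 °C
Reagents that add atoms: none
Why: Br/Li exchange followed by Weinreb ketone synthesis; the chelated tetrahedral intermediate prevents over-addition and the (S)-centre is not α to the carbonyl.

**Step 6**
Reactants: 7, the β-alkoxy aryl ketone
Product: 8, (1R)-2-[(4S)-2,2-dimethyl-1,3-dioxolan-4-yl]-1-[5-(methoxymethoxy)-2,2-dimethyl-2H-chromen-8-yl]ethan-1-ol (1,3-syn)
Conditions: LiI (excess), LiAlH4, Et2O, –100 °C
Reagents that add atoms: none
Why: Chelation-controlled hydride reduction of a β-alkoxy ketone: Li+ bridges the C=O and the β-dioxolane oxygen and hydride adds to the open face of the six-membered chelate, giving the 1,3-syn alcohol, so the purchased (S)-centre sets the new centre as R; the minor anti diastereomer is removed by chromatography.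

**Step 7**
Reactants: 8, the syn alcohol
Product: 9, tert-butyldimethylsilyl ether of 8
Conditions: TBSOTf, 2,6-lutidine, CH2Cl2, –78 °C
Reagents that add atoms: TBSOTf, CC(C)(C)[Si](C)(C)OS(=O)(=O)C(F)(F)F
Why: Silylation of the hindered benzylic alcohol protects it for the organolithium and oxidation steps.

**Step 8**
Reactants: 9, the silyl ether acetonide
Product: 10, (3R)-3-[(tert-butyldimethylsilyl)oxy]-3-[5-(methoxymethoxy)-2,2-dimethyl-2H-chromen-8-yl]propanal
Conditions: H5IO6, EtOAc, rt
Reagents that add atoms: none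
Why: Periodic acid hydrolyses the terminal acetonide and cleaves the 1,2-diol in one pot (Malaprade cleavage), excising the directing stereocentre, whose carbon becomes the aldehyde (future C4); C2 is untouched.

**Step 9**
Reactants: 11, phloroglucinol
Product: 12, 1,3,5-tris(methoxymethoxy)benzene
Conditions: NaH, MOMCl, DMF, 0 °C → rt
Reagents that add atoms: chloromethyl methyl ether, COCCl
Why: Exhaustive Williamson O-alkylation gives the tris-acetal, which serves as protection and as an ortho-directing group.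

**Step 10**
Reactants: 12, tris-MOM phloroglucinol; 10, the aldehyde
Product: 13, (3R)-3-[(tert-butyldimethylsilyl)oxy]-3-[5-(methoxymethoxy)-2,2-dimethyl-2H-chromen-8-yl]-1-[2,4,6-tris(methoxymethoxy)phenyl]propan-1-ol (mixture at C1)
Conditions: 12, n-BuLi, THF, 0 °C → rt; then 10, –78 °C
Reagents that add atoms: none
Why: Directed ortho-lithiation between two OMOM groups, then 1,2-addition to the aldehyde, forms the C4–C4a bond; the new carbinol mixture is erased in the next step.

**Step 11**
Reactants: 13, the epimeric alcohols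
Product: 14, (3R)-3-[(tert-butyldimethylsilyl)oxy]-3-[5-(methoxymethoxy)-2,2-dimethyl-2H-chromen-8-yl]-1-[2,4,6-tris(methoxymethoxy)phenyl]propan-1-one
Conditions: Dess–Martin periodinane, NaHCO3, CH2Cl2, rt
Reagents that add atoms: none
Why: Dess–Martin oxidation converts both epimers into the single aryl ketone under buffered conditions that do not affect the β-silyloxy centre.

**Step 12**
Reactants: 14, the tris-MOM ketone
Product: 15, (3R)-3-[(tert-butyldimethylsilyl)oxy]-1-[2-hydroxy-4,6-bis(methoxymethoxy)phenyl]-3-[5-(methoxymethoxy)-2,2-dimethyl-2H-chromen-8-yl]propan-1-one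
Conditions: MgBr2·OEt2, Et2O/CH2Cl2, 0 °C → rt
Reagents that add atoms: none
Why: Chelation-assisted acetal cleavage: Mg2+ held between the ketone and one ortho OMOM oxygen activates only that MOM, and the chelated magnesium phenoxide formed blocks a second cleavage.

**Step 13**
Reactants: 15, the silyl ether
Product: 16, (3R)-3-hydroxy-1-[2-hydroxy-4,6-bis(methoxymethoxy)phenyl]-3-[5-(methoxymethoxy)-2,2-dimethyl-2H-chromen-8-yl]propan-1-one
Conditions: HF·pyridine, pyridine, THF, 0 °C
Reagents that add atoms: none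
Why: Buffered fluoride desilylation frees the benzylic alcohol without base (no retro-aldol or E1cB) and without acid strong enough to ionise it.

**Step 14**
Reactants: 16, the (R)-β-hydroxy ketone
Product: 17, (2S)-5,7-bis(methoxymethoxy)-2-[5-(methoxymethoxy)-2,2-dimethyl-2H-chromen-8-yl]chroman-4-one
Conditions: PPh3, DIAD, toluene, 0 °C → rt
Reagents that add atoms: none
Why: Intramolecular Mitsunobu etherification: the ortho phenol displaces the oxyphosphonium in a six-membered SN2 closure with inversion, converting the (R)-carbinol into the (2S)-flavanone.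

**Step 15**
Reactants: 17, the tri-MOM flavanone
Product: 18, Sanggenone H, (2S)-5,7-dihydroxy-2-(5-hydroxy-2,2-dimethyl-2H-chromen-8-yl)chroman-4-one
Conditions: 3 M HCl, MeOH, 40 °C
Reagents that add atoms: none
Why: Acid-catalysed acetal solvolysis removes the three MOM groups under conditions mild enough to leave the flavanone C2 centre and the 2,2-dimethylchromene intact.

**Compound list**
1 | 4-bromoresorcinol | Oc1ccc(Br)c(O)c1 | starting material
2 | 2-bromo-5-(methoxymethoxy)phenol | COCOc1ccc(Br)c(O)c1 | intermediate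
3 | 1-bromo-4-(methoxymethoxy)-2-[(2-methylbut-3-yn-2-yl)oxy]benzene | COCOc1ccc(Br)c(OC(C)(C)C#C)c1 | intermediate
4 | 8-bromo-5-(methoxymethoxy)-2,2-dimethyl-2H-chromene | CC1(C)C=Cc2c(OCOC)ccc(Br)c2O1 | intermediate
5 | methyl (S)-2-(2,2-dimethyl-1,3-dioxolan-4-yl)acetate | COC(=O)C[C@H]1COC(C)(C)O1 | starting material
6 | (S)-2-(2,2-dimethyl-1,3-dioxolan-4-yl)-N-methoxy-N-methylacetamide | CON(C)C(=O)C[C@H]1COC(C)(C)O1 | intermediate
7 | 2-[(4S)-2,2-dimethyl-1,3-dioxolan-4-yl]-1-[5-(methoxymethoxy)-2,2-dimethyl-2H-chromen-8-yl]ethan-1-one | CC1(C)C=Cc2c(OCOC)ccc(C(=O)C[C@H]3COC(C)(C)O3)c2O1 | intermediate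
8 | (1R)-2-[(4S)-2,2-dimethyl-1,3-dioxolan-4-yl]-1-[5-(methoxymethoxy)-2,2-dimethyl-2H-chromen-8-yl]ethan-1-ol | CC1(C)C=Cc2c(OCOC)ccc([C@H](O)C[C@H]3COC(C)(C)O3)c2O1 | intermediate
9 | TBS ether of 8 | CC1(C)C=Cc2c(OCOC)ccc([C@H](O[Si](C)(C)C(C)(C)C)C[C@H]3COC(C)(C)O3)c2O1 | intermediate
10 | (3R)-3-(TBSO)-3-[5-(methoxymethoxy)-2,2-dimethyl-2H-chromen-8-yl]propanal | CC1(C)C=Cc2c(OCOC)ccc([C@H](O[Si](C)(C)C(C)(C)C)CC=O)c2O1 | intermediate
11 | phloroglucinol | Oc1cc(O)cc(O)c1 | starting material
12 | 1,3,5-tris(methoxymethoxy)benzene | COCOc1cc(OCOC)cc(OCOC)c1 | intermediate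
13 | (3R)-3-(TBSO)-3-[5-(methoxymethoxy)-2,2-dimethyl-2H-chromen-8-yl]-1-[2,4,6-tris(methoxymethoxy)phenyl]propan-1-ol (C1 epimers) | CC1(C)C=Cc2c(OCOC)ccc([C@H](O[Si](C)(C)C(C)(C)C)CC(O)c3c(OCOC)cc(OCOC)cc3OCOC)c2O1 | intermediate
14 | ketone from 13 | CC1(C)C=Cc2c(OCOC)ccc([C@H](O[Si](C)(C)C(C)(C)C)CC(=O)c3c(OCOC)cc(OCOC)cc3OCOC)c2O1 | intermediate
15 | (3R)-3-(TBSO)-1-[2-hydroxy-4,6-bis(methoxymethoxy)phenyl]-3-[5-(methoxymethoxy)-2,2-dimethyl-2H-chromen-8-yl]propan-1-one | CC1(C)C=Cc2c(OCOC)ccc([C@H](O[Si](C)(C)C(C)(C)C)CC(=O)c3c(O)cc(OCOC)cc3OCOC)c2O1 | intermediate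
16 | (3R)-3-hydroxy-1-[2-hydroxy-4,6-bis(methoxymethoxy)phenyl]-3-[5-(methoxymethoxy)-2,2-dimethyl-2H-chromen-8-yl]propan-1-one | CC1(C)C=Cc2c(OCOC)ccc([C@H](O)CC(=O)c3c(O)cc(OCOC)cc3OCOC)c2O1 | intermediate
17 | (2S)-5,7-bis(methoxymethoxy)-2-[5-(methoxymethoxy)-2,2-dimethyl-2H-chromen-8-yl]chroman-4-one | CC1(C)C=Cc2c(OCOC)ccc([C@@H]3CC(=O)c4c(OCOC)cc(OCOC)cc4O3)c2O1 | intermediate
18 | Sanggenone H | CC1(C)C=Cc2c(O)ccc([C@@H]3CC(=O)c4c(O)cc(O)cc4O3)c2O1 | target

**Totals**
Total steps: 15. Longest linear sequence: 13 (steps 1–3, 5–8, 10–15).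

**Steps most likely to fail**
1. Step 14 (Mitsunobu). The electron-rich benzylic oxyphosphonium may ionise (loss of ee) or eliminate to the chalcone. Fallback: close the other C–O bond (O1–C8a) with retention at C2. Use a 2-fluoro-4,6-bis(MOMO)phenyl-lithium in step 10 and cyclise the carbinol alkoxide by intramolecular SNAr. The required (S)-carbinol comes from the same ketone 7 by acetonide removal and Evans–Saksena anti reduction.
2. Step 6 (chelation-controlled reduction). The chromene oxygen may compete for Li+ and lower the syn selectivity. Fallback: hydrolyse the acetonide of 7 to the β,γ-dihydroxy ketone, use hydroxyl-directed Narasaka–Prasad reduction (Et2BOMe, NaBH4), then re-form the terminal acetonide to rejoin the route at 8.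
3. Step 12 (selective removal of one ortho MOM). Over-cleavage or loss of the silyl ether is possible. Fallback: avoid any selective deprotection by forming C4–C4a through ortho-specific hydroxyalkylation of the bromomagnesium salt of 3,5-bis(methoxymethoxy)phenol with aldehyde 10, then MnO2 oxidation, which gives 15 with the phenol already free.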